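## Retrosynthetic overview

1. Feature (germacrane numbering C1–C15): the oxolane oxygen joins the two fully substituted carbons C7 and C10 of the ten-membered ring, and C7 is followed by the C6 carbinol and the cis C4–C5 unit. The array O–C7–C6–C5=C4 is what an allyl group leaves behind when it moves from that oxygen to C7.
2. Key disconnection: one oxonium ylide [2,3]-shift makes C6–C7 and O–C7 and cuts O–C4. It expands a 2,2,6,6-tetrasubstituted oxane (O, C10, C1, C2, C3, C4) into the oxolanone-bridged ten-membered carbocycle.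
3. The oxane comes from (R)-dehydrolinalool (geraniol, Sharpless epoxidation). Shi epoxidation of a dienyl side chain and 6-endo opening of the vinyl epoxide set C1 and C10. The C10 vinyl group becomes the diazo keto ester arm and the C4 ethynyl group the E enol ether.
4. After the shift: exo reduction at C8, ester to enol triflate, Mitsunobu inversion to the methacrylate, C1 oxidation, C6-hydroxyl-directed epoxidation, then carbonylative lactonisation. The epoxidation precedes the lactone because a free oxidant is expected to attack the wrong alkene face.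
5. Ring order: oxane; oxolane together with the ten-membered ring; oxirane; α-methylene lactone.

Key step: step 14

Remark: exo is the oxolane face carrying C11 and C14, endo the face carrying the C1–C6 bridge; the L-fructose-derived enantiomer of the Shi ketone is assumed to be available as a catalyst.

## Route

Step 1
Reactants: 1 geraniol
Product: 2 (2R,3R)-2,3-epoxygeraniol
Conditions: Ti(OiPr)4 (5 mol%), D-(−)-diethyl tartrate (7 mol%), t-BuOOH, 4 Å MS, CH2Cl2, −20 °C
Reagents that add atoms: tert-butyl hydroperoxide CC(C)(C)OO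
Why: Sharpless asymmetric epoxidation of an E allylic alcohol, in which the D-tartrate sets both epoxide carbons by reagent control; the quaternary one becomes C4 of the key precursor.

Step 2
Reactants: 2 (2R,3R)-2,3-epoxygeraniol
Product: 3 (2S,3R)-2-(chloromethyl)-3-methyl-3-(4-methylpent-3-enyl)oxirane
Conditions: PPh3, CCl4, NaHCO3, reflux
Reagents that add atoms: tetrachloromethane ClC(Cl)(Cl)Cl
Why: Appel chlorination of the primary alcohol under buffered neutral conditions leaves the epoxide and both stereocentres untouched.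

Step 3
Reactants: 3 (2S,3R)-2-(chloromethyl)-3-methyl-3-(4-methylpent-3-enyl)oxirane
Product: 5 (R)-3,7-dimethyloct-6-en-1-yn-3-ol [(R)-dehydrolinalool], via chlorovinyl alkoxide 4 (not isolated)
Conditions: n-BuLi (3.3 equiv), THF, −40 to −20 °C; aq. NH4Cl
Reagents that add atoms: none
Why: Base-induced double elimination of a 2,3-epoxy chloride (epoxide opening, then dehydrochlorination) gives the tertiary propargylic alcohol with the C–O stereocentre of the epoxide retained.

Step 4
Reactants: 5 (R)-3,7-dimethyloct-6-en-1-yn-3-ol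
Product: 7 (2E,6R)-6-hydroxy-2,6-dimethyloct-2-en-7-ynal, via allylic alcohol 6 (not isolated)
Conditions: SeO2 (0.3 equiv), t-BuOOH, CH2Cl2, rt; filtration; then MnO2, CH2Cl2, rt
Reagents that add atoms: selenium dioxide O=[Se]=O (catalytic oxygen carrier); tert-butyl hydroperoxide CC(C)(C)OO
Why: Selenium dioxide allylic oxidation (ene reaction, then [2,3]-shift) attacks the E methyl group of the trisubstituted alkene, and MnO2 oxidises only the new primary allylic alcohol.

Step 5
Reactants: 7 (2E,6R)-6-hydroxy-2,6-dimethyloct-2-en-7-ynal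
Product: 8 (3R,6E)-3,7-dimethylnona-6,8-dien-1-yn-3-ol
Conditions: Ph3PCH3Br, KOt-Bu, THF, 0 °C to rt
Reagents that add atoms: methyltriphenylphosphonium bromide C[P+](c1ccccc1)(c1ccccc1)c1ccccc1.[Br-]
Why: Wittig methylenation of the enal gives the conjugated diene and does not touch the E trisubstituted alkene.

Step 6
Reactants: 8 (3R,6E)-3,7-dimethylnona-6,8-dien-1-yn-3-ol
Product: 10 (2R,3S,6R)-2-ethenyl-6-ethynyl-2,6-dimethyloxan-3-ol, via vinyl epoxide 9 (not isolated)
Conditions: ent-Shi ketone (0.3 equiv), Oxone, K2CO3, n-Bu4NHSO4, MeCN–DMM–aq. borate buffer (pH 10.5), 0 °C; extractive work-up; then CSA (0.1 equiv), CH2Cl2, 0 °C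
Reagents that add atoms: Oxone (potassium peroxymonosulfate) [K+].[O-]S(=O)(=O)OO
Why: Shi epoxidation of the more substituted alkene of the diene sets C1 and C10 by catalyst control (6S,7S epoxide), and acid-catalysed 6-endo opening of the hydroxy vinyl epoxide with inversion at the vinyl-stabilised tertiary carbon closes the oxane with the ethenyl group cis to the ethynyl group and trans to the new hydroxyl.

Step 7
Reactants: 10 (2R,3S,6R)-2-ethenyl-6-ethynyl-2,6-dimethyloxan-3-ol
Product: 11 (2R,3S,6R)-3-(tert-butyldimethylsilyloxy)-2-ethenyl-6-ethynyl-2,6-dimethyloxane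
Conditions: TBSOTf, 2,6-lutidine, CH2Cl2, −78 to 0 °C
Reagents that add atoms: tert-butyldimethylsilyl triflate CC(C)(C)[Si](C)(C)OS(=O)(=O)C(F)(F)F
Why: Silyl triflate silylation of the hindered secondary alcohol gives the poorly Lewis-basic ether needed at C1 in the key step.

Step 8
Reactants: 11 (2R,3S,6R)-3-(tert-butyldimethylsilyloxy)-2-ethenyl-6-ethynyl-2,6-dimethyloxane
Product: 13 (2R,3S,6R)-3-(tert-butyldimethylsilyloxy)-2-ethenyl-6-[(E)-2-iodoethenyl]-2,6-dimethyloxane, via alkenylzirconocene 12 (not isolated)
Conditions: Cp2Zr(H)Cl (1.2 equiv), THF, rt; then I2, 0 °C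
Reagents that add atoms: iodine II
Why: Hydrozirconation with the Schwartz reagent is a syn addition that is much faster at the terminal alkyne than at the hindered vinyl group, and iodinolysis with retention gives the E vinyl iodide only.

Step 9
Reactants: 13 (E)-vinyl iodide; 14 4-methoxybenzyl alcohol
Product: 15 (2R,3S,6R)-3-(tert-butyldimethylsilyloxy)-2-ethenyl-6-{(E)-2-[(4-methoxybenzyl)oxy]ethenyl}-2,6-dimethyloxane
Conditions: CuI (10 mol%), 3,4,7,8-tetramethyl-1,10-phenanthroline (20 mol%), Cs2CO3, toluene, 80 °C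
Reagents that add atoms: 4-methoxybenzyl alcohol (reactant 14) COc1ccc(CO)cc1
Why: Copper-catalysed Ullmann-type C–O coupling of a vinyl iodide with an alcohol proceeds with retention of alkene geometry, so the E enol ether is obtained.

Step 10
Reactants: 15 (E)-PMB enol ether
Product: 17 2-[(2R,3S,6R)-3-(tert-butyldimethylsilyloxy)-6-{(E)-2-[(4-methoxybenzyl)oxy]ethenyl}-2,6-dimethyloxan-2-yl]ethanol, via alkylborane 16 (not isolated)
Conditions: 9-BBN (2 equiv), THF, 0 to 50 °C; then NaOH, H2O2, 0 °C
Reagents that add atoms: hydrogen peroxide OO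
Why: Anti-Markovnikov hydroboration–oxidation in which 9-BBN selects the monosubstituted vinyl group over the 1,2-disubstituted enol ether that is shielded by the quaternary C4.

Step 11
Reactants: 17 primary alcohol
Product: 18 2-[(2R,3S,6R)-3-(tert-butyldimethylsilyloxy)-6-{(E)-2-[(4-methoxybenzyl)oxy]ethenyl}-2,6-dimethyloxan-2-yl]acetaldehyde
Conditions: Dess–Martin periodinane, NaHCO3, CH2Cl2, 0 °C
Reagents that add atoms: none
Why: Buffered Dess–Martin oxidation gives the aldehyde without acid that would hydrolyse the enol ether and without base that could open the β-alkoxy aldehyde.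

Step 12
Reactants: 18 aldehyde; 19 methyl diazoacetate
Product: 20 methyl 2-diazo-3-hydroxy-4-[(2R,3S,6R)-3-(tert-butyldimethylsilyloxy)-6-{(E)-2-[(4-methoxybenzyl)oxy]ethenyl}-2,6-dimethyloxan-2-yl]butanoate (both C3 epimers)
Conditions: LDA, methyl diazoacetate, THF, −78 °C; then 18, −78 °C
Reagents that add atoms: methyl diazoacetate (reactant 19) COC(=O)C=[N+]=[N-]
Why: Aldol-type addition of lithiated diazoacetate to the aldehyde is fast at −78 °C, where β-elimination of the ring oxygen does not compete; the new carbinol centre is removed in the next step.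

Step 13
Reactants: 20 α-diazo-β-hydroxy ester
Product: 21 methyl 2-diazo-4-[(2R,3S,6R)-3-(tert-butyldimethylsilyloxy)-6-{(E)-2-[(4-methoxybenzyl)oxy]ethenyl}-2,6-dimethyloxan-2-yl]-3-oxobutanoate
Conditions: Dess–Martin periodinane, NaHCO3, CH2Cl2, rt
Reagents that add atoms: none
Why: Dess–Martin oxidation of α-diazo-β-hydroxy esters gives α-diazo-β-keto esters under neutral conditions that spare the diazo group and the enol ether.

Step 14
Reactants: 21 diazo keto ester
Product: 23 bicyclic keto ester (11-oxabicyclo[6.2.1]undecenone core; Z-4-ene; 8-ketone; 7-CO2Me; 6R-OPMB; 1S-OTBS; C6 and C1 cis on the oxolane), via oxonium ylide 22 (not isolated)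
Conditions: Cu(hfacac)2 (5 mol%), ClCH2CH2Cl, 80 °C, slow addition of 21
Reagents that add atoms: none
Why: Cu(hfacac)2 turns the diazo keto ester into a copper carbenoid that the ring oxygen captures (O–C7 bond; the oxolan-3-one closes by a five-membered attack of oxygen on the carbenoid carbon, exo to the Cu=C bond), and the keto-ester-stabilised oxonium ylide 22 then shifts its alkoxyallyl arm suprafacially by [2,3] (C6–C7 formed, O–C4 broken) through a five-centre envelope, which opens the oxane into the nine-membered oxonene, that is the ten-membered carbocycle through C8–C9. The closest known reaction type is the copper-catalysed oxonium ylide formation and [2,3]-rearrangement of 6-vinyloxan-2-yl diazoketones to Z-11-oxabicyclo[6.2.1]undecenones, and keto ester carbenoids are established partners in [2,3]-shifts of allyl ether ylides. C7 is set by C10, because the arm can only reach the face of the oxolanone on which the former oxane carbons lie, so C6 and C1 end cis on the oxolane. C6 follows from the E enol ether in the envelope that keeps C3 folded under the ylide, the same envelope that makes the new alkene Z. The step needs capture by the axial lone pair of the chair that holds both arms equatorial and both methyls axial: that lone pair is the only one not flanked by four α-carbons, the equatorial OTBS leaves only hydrogens as its 1,3-diaxial neighbours, and the flipped chair can offer only the buried equatorial pair. Preference for oxygen over insertion into C1–H or cyclopropanation of the enol ether rests on the five-membered closure and on copper, and loss of N2 followed by discharge of the oxonium makes the sequence irreversible.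

Step 15
Reactants: 23 bicyclic keto ester
Product: 24 8R alcohol (8-OH endo, cis to C6)
Conditions: NaBH4, MeOH–THF, −40 to −20 °C
Reagents that add atoms: none
Why: Chemoselective borohydride reduction of the ketone; hydride should add to the exo face of the oxolanone, away from the pseudo-axial C7–C6 and C10–C1 bonds of the bridge, which sets C8 as R.

Step 16
Reactants: 24 8R alcohol
Product: 25 8-O-triethylsilyl ether
Conditions: TESOTf, 2,6-lutidine, CH2Cl2, −78 °C
Reagents that add atoms: triethylsilyl triflate CC[Si](CC)(CC)OS(=O)(=O)C(F)(F)F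
Why: Silylation of the β-hydroxy ester under non-basic conditions avoids retro-aldol cleavage and gives an ether that can later be removed in the presence of the TBS ether.

Step 17
Reactants: 25 TES ether methyl ester
Product: 27 methyl ketone (C7–C(=O)CH3), via silyl enolate 26 (not isolated)
Conditions: Me3SiCH2Li (3 equiv), pentane–THF, 0 °C; then MeOH, rt
Reagents that add atoms: (trimethylsilyl)methyllithium [Li]C[Si](C)(C)C
Why: Acylation of (trimethylsilyl)methyllithium by the ester stops at the enolate of the α-silyl ketone, and methanolysis of the C–Si bond gives the methyl ketone without over-addition.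

Step 18
Reactants: 27 methyl ketone
Product: 28 enol triflate (C7–C(OTf)=CH2)
Conditions: KHMDS, THF, −78 °C; then PhNTf2
Reagents that add atoms: N-phenylbis(trifluoromethanesulfonimide) O=S(=O)(N(c1ccccc1)S(=O)(=O)C(F)(F)F)C(F)(F)F
Why: Enolisation can only occur towards the methyl group because C7 is quaternary, and O-triflation of the kinetic enolate gives the 1,1-disubstituted vinyl triflate.

Step 19
Reactants: 28 enol triflate TES ether
Product: 29 8R alcohol enol triflate
Conditions: PPTS (0.2 equiv), MeOH–CH2Cl2, 0 °C to rt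
Reagents that add atoms: none
Why: Acid-catalysed methanolysis cleaves the triethylsilyl ether much faster than the hindered secondary TBS ether, and the PMB ether and the vinyl triflate are stable to it.

Step 20
Reactants: 29 8R alcohol; 30 methacrylic acid
Product: 31 8S methacrylate (ester exo, trans to C6)
Conditions: PPh3, DIAD, toluene, 0 °C to rt
Reagents that add atoms: methacrylic acid (reactant 30) C=C(C)C(=O)O
Why: Mitsunobu esterification displaces the endo oxyphosphonium by SN2 with inversion, the carboxylate entering on the open exo face of the five-membered ring, which sets C8 as S and installs the ester in one step.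

Step 21
Reactants: 31 8S methacrylate
Product: 32 C1 alcohol
Conditions: HF·pyridine, pyridine, THF, 0 °C to rt
Reagents that add atoms: none
Why: Buffered fluoride desilylation removes the TBS ether without touching the methacrylate, the vinyl triflate or the PMB ether.

Step 22
Reactants: 32 C1 alcohol
Product: 33 C1 ketone
Conditions: Dess–Martin periodinane, NaHCO3, CH2Cl2, rt
Reagents that add atoms: none
Why: Dess–Martin oxidation of the only free hydroxyl gives the C1 ketone, which has no epimerisable centre next to it (C10 is quaternary).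

Step 23
Reactants: 33 C1 ketone PMB ether
Product: 34 6R allylic alcohol
Conditions: DDQ, CH2Cl2–pH 7 buffer, 0 °C
Reagents that add atoms: none
Why: Oxidative cleavage of the PMB ether by DDQ (hydride abstraction, then hydrolysis of the oxocarbenium ion) frees the C6 hydroxyl under neutral conditions.

Step 24
Reactants: 34 6R allylic alcohol
Product: 35 (4R,5S)-epoxy alcohol (epoxide cis to the C6 hydroxyl)
Conditions: VO(acac)2 (10 mol%), t-BuOOH (decane), CH2Cl2, 0 °C to rt
Reagents that add atoms: tert-butyl hydroperoxide CC(C)(C)OO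
Why: Hydroxyl-directed vanadium epoxidation of a medium-ring Z allylic alcohol should go through the rotamer with the O–C6–C5=C4 dihedral near 45°, which puts C7 on the far face and delivers oxygen cis to the hydroxyl (4R,5S), whereas a free peracid is expected to attack the open face of the H-eclipsed rotamer and give the other epoxide; the step comes before lactonisation because the lactone locks that rotamer.

Step 25
Reactants: 35 epoxy alcohol enol triflate
Product: 36 target CNP0241021.1 (4R,5S,6R,7S,8S,10R)
Conditions: Pd(PPh3)4 (10 mol%), CO (1 atm), n-Bu3N, LiCl, MeCN, 65 °C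
Reagents that add atoms: carbon monoxide [C-]#[O+]
Why: Palladium-catalysed carbonylative lactonisation (oxidative addition to the vinyl triflate, CO insertion, capture of the acylpalladium by the C6 hydroxyl) closes the α-methylene-γ-lactone under mildly basic conditions that the epoxide, the methacrylate and the ketone tolerate.

## Compound list

1 | geraniol | OC/C=C(\C)CCC=C(C)C | starting material
2 | (2R,3R)-2,3-epoxygeraniol | OC[C@H]1O[C@]1(C)CCC=C(C)C | intermediate
3 | (2S,3R)-2-(chloromethyl)-3-methyl-3-(4-methylpent-3-enyl)oxirane | ClC[C@H]1O[C@]1(C)CCC=C(C)C | intermediate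
4 | lithium (3R)-1-chloro-3,7-dimethylocta-1,6-dien-3-olate (chlorovinyl alkoxide) | [Li]O[C@@](C)(C=CCl)CCC=C(C)C | intermediate
5 | (R)-3,7-dimethyloct-6-en-1-yn-3-ol | C#C[C@](C)(O)CCC=C(C)C | intermediate
6 | (2E,6R)-2,6-dimethyloct-2-en-7-yne-1,6-diol | C#C[C@](C)(O)CC/C=C(\C)CO | intermediate
7 | (2E,6R)-6-hydroxy-2,6-dimethyloct-2-en-7-ynal | C#C[C@](C)(O)CC/C=C(\C)C=O | intermediate
8 | (3R,6E)-3,7-dimethylnona-6,8-dien-1-yn-3-ol | C#C[C@](C)(O)CC/C=C(\C)C=C | intermediate
9 | (3R,6S,7S)-6,7-epoxy-3,7-dimethylnon-8-en-1-yn-3-ol | C#C[C@](C)(O)CC[C@@H]1O[C@@]1(C)C=C | intermediate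
10 | (2R,3S,6R)-2-ethenyl-6-ethynyl-2,6-dimethyloxan-3-ol | C=C[C@@]1(C)O[C@@](C)(C#C)CC[C@@H]1O | intermediate
11 | TBS ether of 10 | C=C[C@@]1(C)O[C@@](C)(C#C)CC[C@@H]1O[Si](C)(C)C(C)(C)C | intermediate
12 | (E)-alkenylzirconocene chloride from 11 | C=C[C@@]1(C)O[C@@](C)(/C=C/[Zr](Cl)(C2C=CC=C2)C2C=CC=C2)CC[C@@H]1O[Si](C)(C)C(C)(C)C | intermediate
13 | (E)-2-iodoethenyl oxane | C=C[C@@]1(C)O[C@@](C)(/C=C/I)CC[C@@H]1O[Si](C)(C)C(C)(C)C | intermediate
14 | 4-methoxybenzyl alcohol | COc1ccc(CO)cc1 | starting material
15 | (E)-PMB enol ether | C=C[C@@]1(C)O[C@@](C)(/C=C/OCc2ccc(OC)cc2)CC[C@@H]1O[Si](C)(C)C(C)(C)C | intermediate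
16 | B-alkyl-9-borabicyclo[3.3.1]nonane from 15 | C3CC4CCCC(C3)B4CC[C@@]1(C)O[C@@](C)(/C=C/OCc2ccc(OC)cc2)CC[C@@H]1O[Si](C)(C)C(C)(C)C | intermediate
17 | primary alcohol (C8–OH arm) | OCC[C@@]1(C)O[C@@](C)(/C=C/OCc2ccc(OC)cc2)CC[C@@H]1O[Si](C)(C)C(C)(C)C | intermediate
18 | aldehyde (C8 arm) | O=CC[C@@]1(C)O[C@@](C)(/C=C/OCc2ccc(OC)cc2)CC[C@@H]1O[Si](C)(C)C(C)(C)C | intermediate
19 | methyl diazoacetate | COC(=O)C=[N+]=[N-] | starting material
20 | α-diazo-β-hydroxy ester | COC(=O)C(=[N+]=[N-])C(O)C[C@@]1(C)O[C@@](C)(/C=C/OCc2ccc(OC)cc2)CC[C@@H]1O[Si](C)(C)C(C)(C)C | intermediate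
21 | diazo keto ester (key precursor) | COC(=O)C(=[N+]=[N-])C(=O)C[C@@]1(C)O[C@@](C)(/C=C/OCc2ccc(OC)cc2)CC[C@@H]1O[Si](C)(C)C(C)(C)C | intermediate
22 | bicyclic oxonium ylide | COC(=O)[C-]1C(=O)C[C@@]2(C)[O+]1[C@@](C)(/C=C/OCc3ccc(OC)cc3)CC[C@@H]2O[Si](C)(C)C(C)(C)C | intermediate
23 | bicyclic keto ester (key product) | O=C1C[C@@]2(C)O[C@]1(C(=O)OC)[C@H](OCc3ccc(OC)cc3)/C=C(/C)CC[C@@H]2O[Si](C)(C)C(C)(C)C | intermediate
24 | 8R alcohol | O[C@@H]1C[C@@]2(C)O[C@]1(C(=O)OC)[C@H](OCc3ccc(OC)cc3)/C=C(/C)CC[C@@H]2O[Si](C)(C)C(C)(C)C | intermediate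
25 | 8-O-TES ether | CC[Si](CC)(CC)O[C@@H]1C[C@@]2(C)O[C@]1(C(=O)OC)[C@H](OCc3ccc(OC)cc3)/C=C(/C)CC[C@@H]2O[Si](C)(C)C(C)(C)C | intermediate
26 | lithium enolate of the α-trimethylsilyl ketone | CC[Si](CC)(CC)O[C@@H]1C[C@@]2(C)O[C@]1(C(O[Li])=C[Si](C)(C)C)[C@H](OCc3ccc(OC)cc3)/C=C(/C)CC[C@@H]2O[Si](C)(C)C(C)(C)C | intermediate
27 | methyl ketone | CC[Si](CC)(CC)O[C@@H]1C[C@@]2(C)O[C@]1(C(C)=O)[C@H](OCc3ccc(OC)cc3)/C=C(/C)CC[C@@H]2O[Si](C)(C)C(C)(C)C | intermediate
28 | enol triflate | CC[Si](CC)(CC)O[C@@H]1C[C@@]2(C)O[C@]1(C(=C)OS(=O)(=O)C(F)(F)F)[C@H](OCc3ccc(OC)cc3)/C=C(/C)CC[C@@H]2O[Si](C)(C)C(C)(C)C | intermediate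
29 | 8R alcohol enol triflate | O[C@@H]1C[C@@]2(C)O[C@]1(C(=C)OS(=O)(=O)C(F)(F)F)[C@H](OCc3ccc(OC)cc3)/C=C(/C)CC[C@@H]2O[Si](C)(C)C(C)(C)C | intermediate
30 | methacrylic acid | C=C(C)C(=O)O | starting material
31 | 8S methacrylate | C=C(C)C(=O)O[C@H]1C[C@@]2(C)O[C@]1(C(=C)OS(=O)(=O)C(F)(F)F)[C@H](OCc3ccc(OC)cc3)/C=C(/C)CC[C@@H]2O[Si](C)(C)C(C)(C)C | intermediate
32 | C1 alcohol | C=C(C)C(=O)O[C@H]1C[C@@]2(C)O[C@]1(C(=C)OS(=O)(=O)C(F)(F)F)[C@H](OCc3ccc(OC)cc3)/C=C(/C)CC[C@@H]2O | intermediate
33 | C1 ketone | C=C(C)C(=O)O[C@H]1C[C@@]2(C)O[C@]1(C(=C)OS(=O)(=O)C(F)(F)F)[C@H](OCc3ccc(OC)cc3)/C=C(/C)CCC2=O | intermediate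
34 | 6R allylic alcohol | C=C(C)C(=O)O[C@H]1C[C@@]2(C)O[C@]1(C(=C)OS(=O)(=O)C(F)(F)F)[C@H](O)/C=C(/C)CCC2=O | intermediate
35 | (4R,5S)-epoxy alcohol | C=C(C)C(=O)O[C@H]1C[C@@]2(C)O[C@]1(C(=C)OS(=O)(=O)C(F)(F)F)[C@H](O)[C@@H]1O[C@]1(C)CCC2=O | intermediate
36 | CNP0241021.1 | C=C(C)C(=O)O[C@H]1C[C@@]2(C)O[C@@]13C(=C)C(=O)O[C@@H]3[C@@H]1O[C@]1(C)CCC2=O | target

## Step count

Total: 25 steps. Longest linear sequence: 25 steps (1 to 36); the building blocks 14, 19 and 30 enter without prior steps.

## Steps most likely to fail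

Step 14 (key step). The carbenoid may be captured by the equatorial lone pair or from the flipped chair, which would give the E alkene and the C6 epimer. It may also insert into the axial C1–H bond or cyclopropanate the enol ether, and the ylide may collapse ionically with loss of the C6 configuration. Fallback: the ylide is reached without a diazo compound or copper. From aldehyde 18, Corey–Fuchs olefination (CBr4, PPh3, Et3N, CH2Cl2) would give the dibromoalkene F1. Treatment with n-BuLi and then methyl chloroformate would give the alkynoate F2. Gold(I)-catalysed oxidation of the alkyne with 8-methylquinoline N-oxide generates the α-oxo gold carbene at C7 at room temperature; capture by the ring oxygen and the [2,3]-shift return to 23.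

Step 20. Substitution at C8 is slowed by the quaternary C7, so elimination towards C9 or a 1,2-shift assisted by the ring oxygen may compete, or the alcohol may simply be returned. Fallback without substitution at C8: from 29, HF·pyridine would give the diol F3, Dess–Martin oxidation the diketone F4, and DDQ the β-hydroxy ketone F5. Me4NBH(OAc)3 (Evans–Saksena reduction) should then deliver hydride from the C6 alkoxyborohydride to the endo face of C8 only, leaving the undirected C1 ketone and giving the diol F6 with the 8S configuration. Acylation of the more accessible ring hydroxyl with methacrylic anhydride and DMAP at low temperature rejoins the route at 34.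

Step 24. Facial selectivity may be poor if the bridged ring cannot reach the syn-clinal rotamer, in which case the trans epoxy alcohol would form; the epoxy alcohol may also open or undergo Payne migration on the Lewis acidic metal. Fallback: reagent control in place of substrate control, using Ti(OiPr)4, L-(+)-diisopropyl tartrate, t-BuOOH, 4 Å MS, CH2Cl2, −20 °C. The 6R carbinol is the matched, erythro-forming partner of this tartrate. The fallback runs from 34 to 35 and makes no new compound (F0).

## Further compounds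

F1 | step 14 | dibromoalkene from 18 | BrC(Br)=CC[C@@]1(C)O[C@@](C)(/C=C/OCc2ccc(OC)cc2)CC[C@@H]1O[Si](C)(C)C(C)(C)C
F2 | step 14 | alkynoate (methyl 4-substituted but-2-ynoate) | COC(=O)C#CC[C@@]1(C)O[C@@](C)(/C=C/OCc2ccc(OC)cc2)CC[C@@H]1O[Si](C)(C)C(C)(C)C
F3 | step 20 | 1,8-diol enol triflate | O[C@@H]1C[C@@]2(C)O[C@]1(C(=C)OS(=O)(=O)C(F)(F)F)[C@H](OCc3ccc(OC)cc3)/C=C(/C)CC[C@@H]2O
F4 | step 20 | 1,8-diketone | O=C1C[C@@]2(C)O[C@]1(C(=C)OS(=O)(=O)C(F)(F)F)[C@H](OCc3ccc(OC)cc3)/C=C(/C)CCC2=O
F5 | step 20 | 6-hydroxy-1,8-diketone | O=C1C[C@@]2(C)O[C@]1(C(=C)OS(=O)(=O)C(F)(F)F)[C@H](O)/C=C(/C)CCC2=O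
F6 | step 20 | 6R,8S-diol 1-ketone | O[C@H]1C[C@@]2(C)O[C@]1(C(=C)OS(=O)(=O)C(F)(F)F)[C@H](O)/C=C(/C)CCC2=O
F0 | step 24 | none | none
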